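Ring B (seven-membered: C1 ester carbon, C2, C3, C7, C8, C9, C10) is disconnected at C2–C3 and C7–C8. The feature exploited is the fused, fully substituted pair C3(CH3)/C7(O) of ring A (C3–C7, isopropyl on C6) with oxygen at C1, β to C3: C3=C7 becomes a cyclopentanone silyl enol ether and C1, C2, C8, C9, C10 a 3-alkoxycyclopentenone. One De Mayo operation, [2+2] photocycloaddition then acid-induced retro-aldol cleavage of the C2–C8 cyclobutane bond, should form both bonds and both quaternary stereocentres and expand the enone to ring B. The precursors are a limonene-derived, regiodefined tert-butyldimethylsilyl enol ether and racemic 3-ethoxy-5-methylcyclopent-2-en-1-one.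

Key step: step 7

Numbering: the skeleton locants C1–C10 defined above are used for all bicyclic compounds; α is the face of the bicycle that carries the C3 methyl group.

Assumption: the methylated enone is used as the racemate and the two products of the photochemical step are drawn without a C10 descriptor, because C10 is epimerisable beside the C1 carbonyl and becomes sp2 in step 8.

Step 1
Reactants: 1 (S)-limonene, (4S)-1-methyl-4-(prop-1-en-2-yl)cyclohex-1-ene
Product: 2 (S)-p-menth-1-ene, (4S)-1-methyl-4-(propan-2-yl)cyclohex-1-ene
Conditions: H2 (1 atm), RhCl(PPh3)3 (cat.), toluene, 25 °C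
Reagents that add atoms: none
Why: Homogeneous catalytic hydrogenation with RhCl(PPh3)3 should reduce the unhindered 1,1-disubstituted isopropenyl group far faster than the trisubstituted ring alkene, and the existing stereocentre is not touched.

Step 2
Reactants: 2 (S)-p-menth-1-ene
Product: 4 (3S)-6-oxo-3-(propan-2-yl)heptanal, via secondary ozonide 3 (not isolated)
Conditions: O3, CH2Cl2, −78 °C; then Me2S, −78 → 25 °C
Reagents that add atoms: ozone, [O-][O+]=O
Why: Ozonolysis with reductive work-up (cycloaddition, cycloreversion and recombination to the ozonide, then reduction by Me2S) should cleave the only alkene to a methyl ketone and an aldehyde, and the stereocentre is α to neither carbonyl.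

Step 3
Reactants: 4 (3S)-6-oxo-3-(propan-2-yl)heptanal
Product: 5 (5R)-2-methyl-5-(propan-2-yl)cyclopent-1-ene-1-carbaldehyde
Conditions: piperidine, AcOH, toluene, 80 °C
Reagents that add atoms: none
Why: Amine-catalysed intramolecular aldol condensation, in which the piperidine enamine of the aldehyde should add to the methyl ketone to close the five-membered ring and dehydration gives the conjugated enal, while the isopropyl-bearing stereocentre is not acidic in either compound.

Step 4
Reactants: 5 (5R)-2-methyl-5-(propan-2-yl)cyclopent-1-ene-1-carbaldehyde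
Product: 6 (5R)-2-methyl-5-(propan-2-yl)cyclopent-1-en-1-yl formate
Conditions: 30% H2O2 (1.5 equiv), bis(2-nitrophenyl) diselenide (cat.), CH2Cl2, 25 °C
Reagents that add atoms: hydrogen peroxide, OO
Why: Baeyer–Villiger oxidation of an α,β-unsaturated aldehyde by the areneperseleninic acid formed in situ, in which the electron-rich tetrasubstituted alkenyl group should migrate in preference to hydride, so that the enol formate locks the double bond between the methyl-bearing and the oxygenated carbon.

Step 5
Reactants: 6 (5R)-2-methyl-5-(propan-2-yl)cyclopent-1-en-1-yl formate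
Product: 8 tert-butyldimethyl{[(5R)-2-methyl-5-(propan-2-yl)cyclopent-1-en-1-yl]oxy}silane, via lithium enolate 7 (not isolated)
Conditions: MeLi (2.1 equiv), THF, 0 °C (6 added to MeLi); then TBSCl, DMPU, −78 → 25 °C
Reagents that add atoms: tert-butyldimethylsilyl chloride, CC(C)(C)[Si](C)(C)Cl
Why: Enol ester cleavage by MeLi releases the lithium enolate regiospecifically (the second equivalent consumes the acetaldehyde formed), and without a proton source it cannot equilibrate toward C6 before O-silylation, so the C3=C7 position and the C6 configuration are retained.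

Step 6
Reactants: 9 3-ethoxycyclopent-2-en-1-one
Product: 11 rac-3-ethoxy-5-methylcyclopent-2-en-1-one, via lithium dienolate 10 (not isolated)
Conditions: LiN(iPr)2, THF, −78 °C; then MeI, −78 → 0 °C
Reagents that add atoms: iodomethane, CI
Why: Stork–Danheiser α′-alkylation, in which kinetic deprotonation of the vinylogous ester at C5 and methylation of the cross-conjugated enolate place the methyl group next to the carbonyl (the future C10 next to C1), the new stereocentre being formed as a racemate that is not needed.

Step 7
Reactants: 8 tert-butyldimethylsilyl enol ether; 11 rac-3-ethoxy-5-methylcyclopent-2-en-1-one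
Product: 13 cis-fused hydroazulene-1,8-dione carrying OTBS at C7 (3R,6R,7S; C10 epimers), via cyclobutane photoadduct 12 (not isolated)
Conditions: hν (medium-pressure Hg lamp, Pyrex filter, λ > 290 nm), 8 (3 equiv), degassed CH2Cl2, −40 °C; excess 8 recovered by bulb-to-bulb distillation; then 1 M HCl, THF, 25 °C
Reagents that add atoms: water, O
Why: Excitation of vinylogous ester 11 (n→π*, then intersystem crossing) gives a triplet enone that should add stepwise to the electron-rich C3=C7 bond of 8, first C2–C3 and then, after spin inversion of the 1,4-biradical with its two oxygen-stabilised tertiary radical centres, C7–C8, to give cyclobutane 12; acid then protonates the C1 carbonyl of this donor–acceptor cyclobutane, the ethoxy lone pair pushes out the C2–C8 bond (retro-aldol of a β-alkoxy ketone, C8 being a tertiary ether and not an acetal), and hydration of the oxocarbenium ion followed by loss of ethanol leaves the C8 ketone of 13. The closest known reaction type is the De Mayo reaction, together with the [2+2] photocycloaddition of cyclic enones to silyl enol ethers. The only ring closed by bond formation is the transient four-membered ring (radical–radical combination within the 1,4-biradical); ring B is not cyclised but arises when the bond shared by the four-membered and five-membered rings of the bicyclo[3.2.0]heptanone is cleaved, a two-carbon expansion of the cyclopentenone. C3 and C7 are set together: both new bonds form on one face of the alkene because a cyclobutane on a cyclopentane must be cis-fused, which places CH3 and OTBS cis, and that face is the one anti to the C6 isopropyl group, so that isopropyl, OTBS and CH3 all end α. The step needs head-to-tail regiochemistry and anti facial selectivity: the former should be secured because the fully substituted, ethoxy-bearing C8 is blocked for the first bond while the unsubstituted C2 attacks the methyl-bearing C3 and leaves the radical on the oxygenated C7, the latter by the isopropyl group next to C7, since a biradical formed on the wrong face cannot close beside it and reverts. The C2, C8 and C10 configurations of 12 do not matter, because C2 and C8 lose their stereochemistry on fragmentation and C10 is planarised in step 8.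

Step 8
Reactants: 13 cis-fused hydroazulene-1,8-dione
Product: 14 conjugated bis(enol triflate), C1(OTf)=C10(CH3) and C8(OTf)=C9 (3R,6R,7S)
Conditions: Tf2O (3 equiv), 2,6-di-tert-butyl-4-methylpyridine (3.5 equiv), CH2Cl2, 0 → 40 °C
Reagents that add atoms: trifluoromethanesulfonic anhydride, O=S(=O)(OS(=O)(=O)C(F)(F)F)C(F)(F)F
Why: Enol triflate formation by O-sulfonylation of each ketone and loss of an α-proton to the hindered base, in which C8 can only enolise toward C9 and C1 should lose the tertiary C10–H and not the C2–H shielded by the quaternary C3, giving the more substituted conjugated dienyl bis(triflate) and removing the C10 stereocentre.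

Step 9
Reactants: 14 conjugated bis(enol triflate)
Product: 15 ring B diene, C1=C10(CH3) and C8=C9, C7 OTBS (3R,6R,7S)
Conditions: Pd(OAc)2 (cat.), PPh3, HCO2H, Bu3N, DMF, 60 °C
Reagents that add atoms: none
Why: Palladium-catalysed formate reduction of enol triflates, in which oxidative addition of each C–OTf bond to zerovalent palladium, exchange of triflate for formate, decarboxylation to a vinylpalladium hydride and reductive elimination should replace both triflates by hydrogen without moving the double bonds.

Step 10
Reactants: 15 ring B diene
Product: 16 ring B 1(10)-ene with C7 OTBS (3R,6R,7S)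
Conditions: H2 (1 atm), RhCl(PPh3)3 (cat.), benzene, 25 °C
Reagents that add atoms: none
Why: Homogeneous hydrogenation with RhCl(PPh3)3 is highly sensitive to alkene substitution, so 1,2-addition of hydrogen should occur at the cis-disubstituted C8=C9 bond and leave the trisubstituted C1=C10 bond, with no stereocentre formed.

Step 11
Reactants: 16 ring B 1(10)-ene with C7 OTBS
Product: 17 tertiary alkenol, C1=C10(CH3) with free α C7 hydroxyl (3R,6R,7S)
Conditions: Bu4NF (3 equiv), THF, 60 °C
Reagents that add atoms: none
Why: Fluoride-mediated desilylation, driven by the strong Si–F bond, should free the hindered tertiary C7 hydroxyl under basic conditions that affect neither the alkene nor the stereocentres.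

Step 12
Reactants: 17 tertiary alkenol
Product: 18 epoxy alcohol, α-epoxide across C1–C10 syn to the C7 hydroxyl (1R,3R,6R,7S,10S)
Conditions: VO(acac)2 (cat.), t-BuOOH, toluene, 25 °C
Reagents that add atoms: tert-butyl hydroperoxide, CC(C)(C)OO
Why: Hydroxyl-directed vanadium-catalysed epoxidation, in which the C7 alkoxide binds the vanadium alkylperoxide and should deliver oxygen across ring B to the α face of C1=C10 (bishomoallylic by both the C8–C9 and the C2–C3 tether), setting C1 and C10 with the epoxide syn to the C7 hydroxyl, an arrangement from which that hydroxyl cannot open the epoxide by rear-side attack.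

Step 13
Reactants: 18 epoxy alcohol
Product: 19 triol, C1 hydroxyl α, C10 hydroxyl β, C7 hydroxyl α (1R,3R,6R,7S,10R)
Conditions: 0.1 M aq HClO4, THF, 0 °C
Reagents that add atoms: water, O
Why: Acid-catalysed epoxide hydrolysis of borderline SN2 type, in which water should attack the protonated epoxide at the tertiary C10 from the β face with inversion while the epoxide oxygen stays on C1, so that the C10 hydroxyl ends β, the C10 methyl α and the C1 hydroxyl α (trans-diol).

Step 14
Reactants: 19 triol; 20 4-methoxybenzoyl chloride
Product: 21 target, (1R,3aR,5R,6R,8aS)-6,8a-dihydroxy-3a,6-dimethyl-1-(propan-2-yl)decahydroazulen-5-yl 4-methoxybenzoate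
Conditions: 20 (1.2 equiv), pyridine, DMAP (cat.), CH2Cl2, 0 → 25 °C
Reagents that add atoms: none
Why: Nucleophilic-catalysed O-acylation should occur only at the secondary C1 hydroxyl, the tertiary C7 and C10 hydroxyls being too hindered to react under these conditions, and it proceeds with retention at C1.

Compound list
1 | (S)-limonene, (4S)-1-methyl-4-(prop-1-en-2-yl)cyclohex-1-ene | CC1=CC[C@H](CC1)C(=C)C | starting material
2 | (S)-p-menth-1-ene, (4S)-1-methyl-4-(propan-2-yl)cyclohex-1-ene | CC1=CC[C@H](CC1)C(C)C | intermediate
3 | secondary ozonide of 2, 1-methyl-4-(propan-2-yl)-7,8,9-trioxabicyclo[4.2.1]nonane (isopropyl carbon as in 2, acetal carbons as formed) | CC12CC[C@H](C(C)C)CC(OO1)O2 | intermediate (not isolated)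
4 | (3S)-6-oxo-3-(propan-2-yl)heptanal | O=CC[C@H](CCC(C)=O)C(C)C | intermediate
5 | (5R)-2-methyl-5-(propan-2-yl)cyclopent-1-ene-1-carbaldehyde | O=CC1=C(C)CC[C@@H]1C(C)C | intermediate
6 | (5R)-2-methyl-5-(propan-2-yl)cyclopent-1-en-1-yl formate | O=COC1=C(C)CC[C@@H]1C(C)C | intermediate
7 | lithium (5R)-2-methyl-5-(propan-2-yl)cyclopent-1-en-1-olate | [Li+].[O-]C1=C(C)CC[C@@H]1C(C)C | intermediate (not isolated)
8 | tert-butyldimethyl{[(5R)-2-methyl-5-(propan-2-yl)cyclopent-1-en-1-yl]oxy}silane | CC1=C(O[Si](C)(C)C(C)(C)C)[C@@H](C(C)C)CC1 | intermediate
9 | 3-ethoxycyclopent-2-en-1-one | CCOC1=CC(=O)CC1 | starting material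
10 | lithium 4-ethoxycyclopenta-1,3-dien-2-olate (α′-enolate of 9) | [Li+].CCOC1=CC([O-])=CC1 | intermediate (not isolated)
11 | rac-3-ethoxy-5-methylcyclopent-2-en-1-one | CCOC1=CC(=O)C(C)C1 | intermediate
12 | cyclobutane photoadduct, 7-[(tert-butyldimethylsilyl)oxy]-6-ethoxy-1,4-dimethyl-8-(propan-2-yl)tricyclo[5.3.0.0^2,6]decan-3-one; in skeleton numbering C1 ketone, C8 ethoxy, C7 OTBS, new bonds C2–C3 and C7–C8, drawn cis-anti-cis, C10 epimers | O=C1[C@@H]2[C@@]3(C)CC[C@H](C(C)C)[C@@]3(O[Si](C)(C)C(C)(C)C)[C@]2(OCC)CC1C | intermediate (not isolated)
13 | cis-fused hydroazulene-1,8-dione (skeleton numbering): ketones at C1 and C8, methyl at C3 and C10, isopropyl at C6, OTBS at C7; C3 methyl, C6 isopropyl and C7 OTBS all α; (3R,6R,7S), C10 epimers | O=C1C[C@@]2(C)CC[C@H](C(C)C)[C@@]2(O[Si](C)(C)C(C)(C)C)C(=O)CC1C | intermediate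
14 | conjugated bis(enol triflate): C1(OTf)=C10(CH3) and C8(OTf)=C9 in ring B, otherwise as 13; (3R,6R,7S) | CC1=C(OS(=O)(=O)C(F)(F)F)C[C@@]2(C)CC[C@H](C(C)C)[C@@]2(O[Si](C)(C)C(C)(C)C)C(OS(=O)(=O)C(F)(F)F)=C1 | intermediate
15 | ring B diene: C1=C10(CH3) and C8=C9, C7 OTBS; (3R,6R,7S) | CC1=CC[C@@]2(C)CC[C@H](C(C)C)[C@@]2(O[Si](C)(C)C(C)(C)C)C=C1 | intermediate
16 | ring B 1(10)-ene: C1=C10(CH3), C8 and C9 CH2, C7 OTBS; (3R,6R,7S) | CC1=CC[C@@]2(C)CC[C@H](C(C)C)[C@@]2(O[Si](C)(C)C(C)(C)C)CC1 | intermediate
17 | tertiary alkenol: C1=C10(CH3), free α hydroxyl at C7; (3R,6R,7S) | CC1=CC[C@@]2(C)CC[C@H](C(C)C)[C@@]2(O)CC1 | intermediate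
18 | epoxy alcohol: α-epoxide across C1–C10, syn to the α C7 hydroxyl; (1R,3R,6R,7S,10S) | O1[C@@H]2C[C@@]3(C)CC[C@H](C(C)C)[C@@]3(O)CC[C@]12C | intermediate
19 | triol: C1 hydroxyl α, C10 hydroxyl β with C10 methyl α, C7 hydroxyl α; (1R,3R,6R,7S,10R) | O[C@@H]1C[C@@]2(C)CC[C@H](C(C)C)[C@@]2(O)CC[C@@]1(C)O | intermediate
20 | 4-methoxybenzoyl chloride | COc1ccc(cc1)C(Cl)=O | starting material
21 | (1R,3aR,5R,6R,8aS)-6,8a-dihydroxy-3a,6-dimethyl-1-(propan-2-yl)decahydroazulen-5-yl 4-methoxybenzoate; (1R,3R,6R,7S,10R) in skeleton numbering | COc1ccc(C(=O)O[C@@H]2C[C@@]3(C)CC[C@H](C(C)C)[C@@]3(O)CC[C@@]2(C)O)cc1 | target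

Total step count: 14. Longest linear sequence: 13 steps (steps 1–5, then 7–14); step 6 is the one-step side branch.

Steps most likely to fail

Step 7 (photocycloaddition and fragmentation). The hindered tetrasubstituted enol ether may add too slowly to compete with enone decay, coupling may go head-to-head or with weak facial bias, and the acid treatment may also strip the silyl ether. The fallback builds ring B by ring-closing metathesis instead. It sets out from lithium enolate 7, generated from 6 as in step 5. C-Allylation with allyl bromide (THF–DMPU, −78 → 0 °C), anti to the isopropyl group, should give (2R,5R)-2-methyl-5-(propan-2-yl)-2-(prop-2-en-1-yl)cyclopentan-1-one F1. Addition of (3-methylbut-3-en-1-yl)magnesium bromide in the presence of CeCl3 (THF, −78 → 0 °C) from the β face, syn to allyl and anti to isopropyl and methyl, should give (1S,2R,5R)-2-methyl-1-(3-methylbut-3-en-1-yl)-5-(propan-2-yl)-2-(prop-2-en-1-yl)cyclopentan-1-ol F2. Ring-closing metathesis with second-generation Grubbs catalyst (CH2Cl2, 40 °C) then closes C1=C10 and comes back to the route at 17, so that steps 7 to 11 are bypassed.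

Step 8 (bis-enol triflate formation). O-Sulfonylation of the hindered, α-oxygenated C8 carbonyl may stall or trigger a shift next to the electron-poor carbon, and proton loss at C1 may go partly toward C2. The fallback traps regiodefined enolates instead of activating the ketones. It sets out from 13. TMSCl, NaI and Et3N in MeCN (equilibrating conditions) should give the conjugated bis(trimethylsilyl) dienol ether F3. MeLi (2 equiv, THF, 0 °C) releases the dilithium bis-enolate F4. Triflation with N-(5-chloropyridin-2-yl)bis(trifluoromethanesulfonimide) then gives 14, where the route is rejoined.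

Step 10 (partial hydrogenation of the diene). The bulky rhodium catalyst may fail to engage the C8=C9 bond beside the quaternary C7, or long exposure may cause over-reduction or double-bond migration. The fallback replaces metal-catalysed hydrogenation by stoichiometric, metal-free hydrogen transfer from diimide (2-nitrobenzenesulfonohydrazide, Et3N, CH2Cl2, 25 °C). Diimide is a small reagent that reduces a conjugated diene by concerted syn 1,2-addition at its less substituted double bond. The fallback sets out from 15 and comes back at 16 without forming any new compound (F0).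

Further compounds
F1 | step 7 | (2R,5R)-2-methyl-5-(propan-2-yl)-2-(prop-2-en-1-yl)cyclopentan-1-one | C=CC[C@@]1(C)CC[C@H](C(C)C)C1=O
F2 | step 7 | (1S,2R,5R)-2-methyl-1-(3-methylbut-3-en-1-yl)-5-(propan-2-yl)-2-(prop-2-en-1-yl)cyclopentan-1-ol | C=CC[C@@]1(C)CC[C@H](C(C)C)[C@@]1(O)CCC(C)=C
F3 | step 8 | bis(trimethylsilyl) dienol ether of 13, C1(OTMS)=C10(CH3) and C8(OTMS)=C9, C7 OTBS | CC1=C(O[Si](C)(C)C)C[C@@]2(C)CC[C@H](C(C)C)[C@@]2(O[Si](C)(C)C(C)(C)C)C(O[Si](C)(C)C)=C1
F4 | step 8 | dilithium bis-enolate of 13, C1(OLi)=C10(CH3) and C8(OLi)=C9, C7 OTBS | [Li+].[Li+].CC1=C([O-])C[C@@]2(C)CC[C@H](C(C)C)[C@@]2(O[Si](C)(C)C(C)(C)C)C([O-])=C1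
F0 | step 10 | none | none
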